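**Remark on the chemistry:** the SMILES is read as the (2R,3R)-isomer, with the C3 acetoxy group trans to the C2 methyl group and cis to the C2 side chain. Commercial (R)-(−)-linalool is taken as the 3R enantiomer in high enantiomeric purity. (R,R)-Mn(salen)Cl is assumed to give the (3R,4R)-oxide of a 2H-chromene, as it does with 2,2-dimethyl-2H-chromenes.

## The problem

The target is a 3,4-dihydro-2H-chromene: a benzene ring fused to a dihydropyran ring. It carries a methyl ester at C6, an acetoxy group at C3 and, at C2, a methyl group and an (E)-4-hydroxy-4-methylpent-2-enyl chain. The pyran ring holds two adjacent stereocentres: C2 is a fully substituted ether carbon (O1, CH3, chain, C3) and C3 is a secondary acetoxy carbon. The 2R,3R configuration corresponds to anti addition of two oxygens across a (Z)-olefin or syn addition across an (E)-olefin, so phenol opening of an (E)-geranyl epoxide would give the wrong relative configuration. C2 is the hard centre: it must tell CH3 from CH2R, it cannot be corrected later, and it cannot direct C3 because the same two similar groups flank it. C3 therefore has to come from a reagent or a stereospecific reaction. The tertiary allylic alcohol ionises with acid, the ester and acetate exclude hydrides and strong nucleophiles, and the acetate must be placed beside a free tertiary alcohol. The feature that opens the key step is twofold: C8a, the ring carbon bearing O1, is para to the C6 methoxycarbonyl group, and C2 with its methyl, C3 and six-carbon chain has the substitution pattern of C3 of linalool. The O1–C8a bond can therefore be made by nucleophilic aromatic substitution with the alkoxide of a commercial enantiopure tertiary alcohol, so the quaternary centre is bought rather than made. The remaining C3–C4 unit then becomes the cis olefin of a 2H-chromene, a favourable substrate for catalyst-controlled epoxidation.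

## Retrosynthesis

**12 to 11.** The acetyl C–O bond at C3 is cut last. The acetate is the most base-labile group, and a secondary alcohol is acylated much faster than a tertiary one, so no protecting group is needed. The forward step must acylate only the C3 hydroxyl of diol 11.

**11 to 10 to 9.** The C4–H bond and the C3–O bond are traced to epoxide 10 across C3–C4 and then to the cis olefin of 2H-chromene 9. Since C2 cannot direct C3, a catalyst must. The C3=C4 olefin of a 2H-chromene with an acceptor at C6 and a quaternary C2 is among the best substrates for Mn(salen) epoxidation. C4 is the only benzylic carbon, so reductive opening has one sensible regiochemistry. Two stereocentres disappear and 9 keeps only C2. The forward steps must put oxygen on the face of the C2 chain and cleave C4–O without touching the ester, the side-chain olefin or the tertiary allylic alcohol.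

**9 to 8.** The C3=C4 double bond is cut by ring-closing metathesis. Closing at O1–C2 would create the quaternary centre during ring closure, which is the problem being avoided. Closing at C4–C4a would need zerovalent palladium, which ionises allylic aryl ethers. Triene 8 is acyclic in the pyran part. The forward step must join the two terminal vinyl groups and leave the internal (E)-olefin alone.

**8 to 5 (through 6 and 7).** The (E)-CH=CH–C(CH3)2OH terminus is traced to the prenyl terminus of 5 by hydroxyselenation and selenoxide elimination. It is placed after O-arylation so the carbinol oxygen cannot capture the seleniranium ion. It is placed before metathesis so the prenyl olefin cannot form a cyclopentene with the vinyl group, and before the hypochlorite epoxidation. The forward step must select the trisubstituted olefin over the styrene and the vinyl group.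

**5 to 4.** The exocyclic C=CH2 of the styrene is cut by Wittig methylenation. The formyl group of 4 serves twice: it activates the substitution that forms 4 and it becomes C4 of the target. A palladium-catalysed vinylation of an aryl halide is avoided for the reason given above.

**4 to 1 and 2 (through 3).** The O1–C8a bond is cut. The precursors are (R)-linalool 1 and methyl 4-fluoro-3-formylbenzoate 2, both commercial. Cutting O1–C2 instead would require stereocontrolled formation of a tertiary ether. Here the carbinol C–O bond is never broken, so C2 arrives with its configuration. The forward reaction must bring the hindered alkoxide 3 to the C–F carbon faster than to either carbonyl group.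

## Roads not taken

**Alternative 1:** the obvious, biosynthesis-like route cuts O1–C2. Methyl 4-hydroxybenzoate is C-alkylated with a neryl halide to methyl 3-[(2Z)-3,7-dimethylocta-2,6-dien-1-yl]-4-hydroxybenzoate A1. The 2,3-olefin is epoxidised asymmetrically to epoxide A2. Acid-mediated 6-endo attack of the phenol at the tertiary epoxide carbon (inversion) closes the pyran, followed by acetylation and side-chain oxidation. The chosen plan is better for four reasons:
- The required relative configuration needs the (Z)-olefin; the natural (E)-geranyl series gives the wrong one.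
- Ortho C-alkylation of an electron-poor phenol competes with O-alkylation and allylic transposition.
- The epoxidation must distinguish two trisubstituted olefins.
- The ring closure must favour 6-endo over 5-exo attack.

These are three selectivity problems in the steps that set the stereocentres. The chosen plan buys C2 and sets C3 on a favourable substrate.

**Alternative 2:** the same O1–C8a cut, made on a dihydroxylated chain. Methyl 3-[(2E)-3,7-dimethylocta-2,6-dien-1-yl]-4-fluorobenzoate A3 undergoes Sharpless asymmetric dihydroxylation to the (2R,3R)-diol A4. The tertiary alkoxide then closes the pyran by substitution of fluoride with retention at both carbinol carbons. The dihydroxylation must prefer the inner olefin over the more accessible terminal one. In A4 the secondary alkoxide competes for the C–F carbon by closing a five-membered ring, so protection and deprotection are added. A3 itself needs an sp2–sp3 coupling with a geranyl electrophile. In the chosen plan only one oxygen nucleophile exists when the aryl ether is formed, and the ortho formyl group gives extra activation.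

**Alternative 3:** an aryne that takes up O1 and C4 together. Methyl 3,4-didehydrobenzoate A5, from the corresponding ortho-silyl aryl triflate, would add alkoxide 3, and the aryl anion would be formylated by DMF to give 4 in one operation. A5 has no substituent beside the triple bond: the ester is meta to one aryne carbon and para to the other and exerts only a weak inductive bias. A mixture of 4 and its regioisomer A6 is expected. The aryne precursor needs several steps, whereas in 2 the fluorine fixes the regiochemistry and the compound is bought.

Key step: step 1

## Route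

**Step 1**
Reactants: 1 (R)-linalool; 2 methyl 4-fluoro-3-formylbenzoate
Product: 4 methyl 4-{[(3R)-3,7-dimethylocta-1,6-dien-3-yl]oxy}-3-formylbenzoate, via potassium linaloolate 3 (not isolated)
Conditions: KN(SiMe3)2 (1.05 equiv), THF, −20 °C; then 2, THF, −20 to 0 °C
Reagents that add atoms: none
Why: Nucleophilic aromatic substitution by addition–elimination: alkoxide 3 adds to the fluorine-bearing carbon of 2 to give a Meisenheimer complex whose charge is delocalised into the para ester and the ortho formyl group, and fluoride leaves. The closest known reaction type is the preparation of tert-alkyl aryl ethers from potassium tert-alkoxides and ortho- or para-acceptor-substituted fluoroarenes. No ring is closed. No stereocentre is created: the carbinol C–O bond is never broken, so C3 of linalool becomes C2 of the target with retention, the control element being the chiral pool. The step needs chemoselectivity for the C–F carbon over the two carbonyl groups; double activation should make substitution fast at low temperature, addition to the formyl group is reversible and unproductive, and the bulk of 3 slows acyl substitution at the ester. Because the new bond is made at the sp2 carbon, the elimination and racemisation that accompany substitution at a tertiary carbon cannot occur. The product is kept cold and acid-free, since it is a tertiary allylic ether of an acidic phenol.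

**Step 2**
Reactants: 4 methyl 4-{[(3R)-3,7-dimethylocta-1,6-dien-3-yl]oxy}-3-formylbenzoate
Product: 5 methyl 4-{[(3R)-3,7-dimethylocta-1,6-dien-3-yl]oxy}-3-ethenylbenzoate
Conditions: Ph3PCH3Br, KOtBu, THF, 0 °C
Reagents that add atoms: methyltriphenylphosphonium bromide, C[P+](c1ccccc1)(c1ccccc1)c1ccccc1.[Br-]
Why: Wittig methylenation; the non-stabilised ylide should react with the aldehyde far faster than with the ester, and the basic, palladium-free conditions leave the tertiary allylic aryl ether intact.

**Step 3**
Reactants: 5 methyl 4-{[(3R)-3,7-dimethylocta-1,6-dien-3-yl]oxy}-3-ethenylbenzoate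
Product: 8 methyl 3-ethenyl-4-{[(3R,5E)-7-hydroxy-3,7-dimethylocta-1,5-dien-3-yl]oxy}benzoate, via hydroxy selenide 6 (not isolated), via selenoxide 7 (not isolated)
Conditions: N-(phenylselanyl)phthalimide, H2O, CSA (5 mol%), CH2Cl2, 0 °C; then pyridine, 30% H2O2, 0 °C to rt
Reagents that add atoms: water, O
Why: Electrophilic hydroxyselenation of the most electron-rich, trisubstituted olefin (Markovnikov: water at the tertiary carbon, selenium at C6 as a mixture of epimers), then selenoxide syn-elimination. The selenoxide can only take hydrogen from C5, because the carbinol carbon has none, so the (E)-allylic tertiary alcohol should result. The O-aryl group keeps the carbinol oxygen from capturing the seleniranium ion.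

**Step 4**
Reactants: 8 methyl 3-ethenyl-4-{[(3R,5E)-7-hydroxy-3,7-dimethylocta-1,5-dien-3-yl]oxy}benzoate
Product: 9 methyl (2R)-2-[(2E)-4-hydroxy-4-methylpent-2-en-1-yl]-2-methyl-2H-chromene-6-carboxylate
Conditions: second-generation Grubbs catalyst RuCl2(=CHPh)(PCy3)(H2IMes) (3 mol%), CH2Cl2 (0.01 M), 40 °C, exclusion of light
Reagents that add atoms: none
Why: Ring-closing olefin metathesis of the styrene with the vinyl group on the quaternary carbon should give the six-membered 2H-chromene with loss of ethene. The internal (E)-olefin would require a seven-membered ring and is shielded by its carbinol, and with the prenyl terminus already oxidised no cyclopentene can form. C2 is not touched; light is excluded because 2H-chromenes can open photochemically at O1–C2.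

**Step 5**
Reactants: 9 methyl (2R)-2-[(2E)-4-hydroxy-4-methylpent-2-en-1-yl]-2-methyl-2H-chromene-6-carboxylate
Product: 10 methyl (1aR,2R,7bR)-2-[(2E)-4-hydroxy-4-methylpent-2-en-1-yl]-2-methyl-1a,7b-dihydro-2H-oxireno[2,3-c]chromene-6-carboxylate (the 3R,4R-epoxide of 9, oxygen on the face of the C2 chain)
Conditions: (R,R)-Mn(salen)Cl, chloro[(R,R)-N,N′-bis(3,5-di-tert-butylsalicylidene)cyclohexane-1,2-diaminato]manganese, trivalent manganese (4 mol%), 4-phenylpyridine N-oxide (20 mol%), aq. NaOCl (pH 11.3), CH2Cl2, 0 °C
Reagents that add atoms: sodium hypochlorite, [Na+].[O-]Cl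
Why: Jacobsen–Katsuki epoxidation of a cis olefin conjugated to an acceptor-substituted arene and flanked by a quaternary carbon, the most favourable substrate class for this catalyst. The catalyst, not C2, should decide the face and set C3 (and C4) as R, while the trans olefin of the side chain is a poor substrate. Material of the opposite configuration at C2 becomes a diastereomer and is removed by chromatography.

**Step 6**
Reactants: 10 methyl (1aR,2R,7bR)-2-[(2E)-4-hydroxy-4-methylpent-2-en-1-yl]-2-methyl-1a,7b-dihydro-2H-oxireno[2,3-c]chromene-6-carboxylate
Product: 11 methyl (2R,3R)-3-hydroxy-2-[(2E)-4-hydroxy-4-methylpent-2-en-1-yl]-2-methyl-3,4-dihydro-2H-chromene-6-carboxylate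
Conditions: Cp2TiCl2 (2.5 equiv), Mn powder, THF, rt (forms Cp2TiCl, trivalent titanium); then 10, H2O (40 equiv), THF, rt
Reagents that add atoms: none
Why: Titanocene monochloride-mediated reductive epoxide opening: single-electron transfer cleaves the benzylic C4–O bond to the more stabilised radical, which takes a hydrogen atom from the Cp2TiCl–water complex. The C3–O bond is not involved, so C3 keeps its configuration, and the ester, olefin and tertiary allylic alcohol are inert to this reagent.

**Step 7**
Reactants: 11 methyl (2R,3R)-3-hydroxy-2-[(2E)-4-hydroxy-4-methylpent-2-en-1-yl]-2-methyl-3,4-dihydro-2H-chromene-6-carboxylate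
Product: 12 methyl (2R,3R)-3-(acetyloxy)-2-[(2E)-4-hydroxy-4-methylpent-2-en-1-yl]-2-methyl-3,4-dihydro-2H-chromene-6-carboxylate
Conditions: Ac2O (1.3 equiv), pyridine, DMAP (5 mol%), CH2Cl2, 0 °C
Reagents that add atoms: acetic anhydride, CC(=O)OC(C)=O
Why: Nucleophile-catalysed acylation; the secondary C3 hydroxyl should react much faster than the tertiary allylic hydroxyl, which stays free at low temperature with a small excess of anhydride.

## Compound list

1 | (R)-linalool, (3R)-3,7-dimethylocta-1,6-dien-3-ol | C=C[C@](C)(O)CCC=C(C)C | starting material
2 | methyl 4-fluoro-3-formylbenzoate | COC(=O)c1ccc(F)c(C=O)c1 | starting material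
3 | potassium (3R)-3,7-dimethylocta-1,6-dien-3-olate | C=C[C@](C)([O-])CCC=C(C)C.[K+] | intermediate
4 | methyl 4-{[(3R)-3,7-dimethylocta-1,6-dien-3-yl]oxy}-3-formylbenzoate | C=C[C@](C)(Oc1ccc(C(=O)OC)cc1C=O)CCC=C(C)C | intermediate
5 | methyl 4-{[(3R)-3,7-dimethylocta-1,6-dien-3-yl]oxy}-3-ethenylbenzoate | C=C[C@](C)(Oc1ccc(C(=O)OC)cc1C=C)CCC=C(C)C | intermediate
6 | methyl 3-ethenyl-4-{[(3R)-7-hydroxy-3,7-dimethyl-6-(phenylselanyl)oct-1-en-3-yl]oxy}benzoate (both C6 epimers) | C=C[C@](C)(Oc1ccc(C(=O)OC)cc1C=C)CCC([Se]c1ccccc1)C(C)(C)O | intermediate
7 | methyl 4-{[(3R)-6-(benzeneseleninyl)-7-hydroxy-3,7-dimethyloct-1-en-3-yl]oxy}-3-ethenylbenzoate (epimers at C6 and Se) | C=C[C@](C)(Oc1ccc(C(=O)OC)cc1C=C)CCC([Se](=O)c1ccccc1)C(C)(C)O | intermediate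
8 | methyl 3-ethenyl-4-{[(3R,5E)-7-hydroxy-3,7-dimethylocta-1,5-dien-3-yl]oxy}benzoate | C=C[C@](C)(Oc1ccc(C(=O)OC)cc1C=C)C/C=C/C(C)(C)O | intermediate
9 | methyl (2R)-2-[(2E)-4-hydroxy-4-methylpent-2-en-1-yl]-2-methyl-2H-chromene-6-carboxylate | COC(=O)c1ccc2c(c1)C=C[C@@](C)(C/C=C/C(C)(C)O)O2 | intermediate
10 | methyl (1aR,2R,7bR)-2-[(2E)-4-hydroxy-4-methylpent-2-en-1-yl]-2-methyl-1a,7b-dihydro-2H-oxireno[2,3-c]chromene-6-carboxylate | COC(=O)c1ccc2c(c1)[C@H]1O[C@H]1[C@@](C)(C/C=C/C(C)(C)O)O2 | intermediate
11 | methyl (2R,3R)-3-hydroxy-2-[(2E)-4-hydroxy-4-methylpent-2-en-1-yl]-2-methyl-3,4-dihydro-2H-chromene-6-carboxylate | COC(=O)c1ccc2c(c1)C[C@@H](O)[C@@](C)(C/C=C/C(C)(C)O)O2 | intermediate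
12 | methyl (2R,3R)-3-(acetyloxy)-2-[(2E)-4-hydroxy-4-methylpent-2-en-1-yl]-2-methyl-3,4-dihydro-2H-chromene-6-carboxylate | COC(=O)c1ccc2c(c1)C[C@@H](OC(C)=O)[C@@](C)(C/C=C/C(C)(C)O)O2 | target

## Step count and risks

Total step count: 7. Longest linear sequence: 7 steps, from 1 and 2 to 12.

**Step 1 (key step).** The hindered alkoxide may attack the ester or formyl carbonyl instead of the C–F carbon. Transesterification would release methoxide, which would then consume 2. The product ether may also ionise or undergo Claisen rearrangement if warmed. The fallback removes the ester from the substitution step. It sets out from 3, which is combined with 5-bromo-2-fluorobenzaldehyde to give 5-bromo-2-{[(3R)-3,7-dimethylocta-1,6-dien-3-yl]oxy}benzaldehyde F1. Wittig methylenation gives 4-bromo-1-{[(3R)-3,7-dimethylocta-1,6-dien-3-yl]oxy}-2-ethenylbenzene F2. Bromine–lithium exchange (n-BuLi, THF, −78 °C) and inverse quench into ClCO2Me installs the methyl ester, and the route is rejoined at 5.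

**Step 3.** The selenium electrophile may also add to the styrene olefin, and the acid catalyst may ionise the tertiary allylic aryl ether C–O bond. The fallback replaces electrophilic selenium by nucleophilic selenium under non-acidic conditions. It sets out from 5: buffered epoxidation (mCPBA, NaHCO3, CH2Cl2, 0 °C) of the trisubstituted olefin gives methyl 4-{[(3R)-5-(3,3-dimethyloxiran-2-yl)-3-methylpent-1-en-3-yl]oxy}-3-ethenylbenzoate F3. Sodium benzeneselenolate ((PhSe)2, NaBH4, EtOH) opens it at the secondary carbon. The route is rejoined at 6, which is oxidised as before.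

**Step 5.** Facial selectivity may be eroded, because the required face is syn to the larger C2 substituent and the catalyst and substrate preferences may be opposed; turnover may also be slow. The fallback sets C3 by reagent-controlled ketone reduction instead of face-selective epoxidation. It sets out from 9, epoxidised with whatever selectivity is obtained. The mixture of 10 and its diastereomer, methyl (1aS,2R,7bS)-2-[(2E)-4-hydroxy-4-methylpent-2-en-1-yl]-2-methyl-1a,7b-dihydro-2H-oxireno[2,3-c]chromene-6-carboxylate F4, is opened as in step 6. This gives 11 together with methyl (2R,3S)-3-hydroxy-2-[(2E)-4-hydroxy-4-methylpent-2-en-1-yl]-2-methyl-3,4-dihydro-2H-chromene-6-carboxylate F5. Dess–Martin oxidation converges both on methyl (2R)-2-[(2E)-4-hydroxy-4-methylpent-2-en-1-yl]-2-methyl-3-oxo-3,4-dihydro-2H-chromene-6-carboxylate F6. Corey–Bakshi–Shibata reduction with (S)-2-methyl-CBS-oxazaborolidine and catecholborane at −78 °C (C2 as the large group, C4 as the small group) should give the 3R alcohol, and the route is rejoined at 11.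

**Step 6.** The benzylic radical may accept a second electron and eliminate the titanium alkoxide, returning chromene 9, or it may add to the side-chain olefin. The fallback separates C–O cleavage from hydrogen delivery. It sets out from 10: benzeneselenolate ((PhSe)2, NaBH4, EtOH) opens the epoxide at benzylic C4 with inversion to give methyl (2R,3S,4S)-3-hydroxy-2-[(2E)-4-hydroxy-4-methylpent-2-en-1-yl]-2-methyl-4-(phenylselanyl)-3,4-dihydro-2H-chromene-6-carboxylate F7. Radical deselenation (Bu3SnH, AIBN, toluene, 80 °C) then gives 11, where the route is rejoined.

## Further compounds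

F1 | step 1 | 5-bromo-2-{[(3R)-3,7-dimethylocta-1,6-dien-3-yl]oxy}benzaldehyde | C=C[C@](C)(Oc1ccc(Br)cc1C=O)CCC=C(C)C
F2 | step 1 | 4-bromo-1-{[(3R)-3,7-dimethylocta-1,6-dien-3-yl]oxy}-2-ethenylbenzene | C=C[C@](C)(Oc1ccc(Br)cc1C=C)CCC=C(C)C
F3 | step 3 | methyl 4-{[(3R)-5-(3,3-dimethyloxiran-2-yl)-3-methylpent-1-en-3-yl]oxy}-3-ethenylbenzoate (both oxirane epimers) | C=C[C@](C)(Oc1ccc(C(=O)OC)cc1C=C)CCC1OC1(C)C
F4 | step 5 | methyl (1aS,2R,7bS)-2-[(2E)-4-hydroxy-4-methylpent-2-en-1-yl]-2-methyl-1a,7b-dihydro-2H-oxireno[2,3-c]chromene-6-carboxylate | COC(=O)c1ccc2c(c1)[C@@H]1O[C@@H]1[C@@](C)(C/C=C/C(C)(C)O)O2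
F5 | step 5 | methyl (2R,3S)-3-hydroxy-2-[(2E)-4-hydroxy-4-methylpent-2-en-1-yl]-2-methyl-3,4-dihydro-2H-chromene-6-carboxylate | COC(=O)c1ccc2c(c1)C[C@H](O)[C@@](C)(C/C=C/C(C)(C)O)O2
F6 | step 5 | methyl (2R)-2-[(2E)-4-hydroxy-4-methylpent-2-en-1-yl]-2-methyl-3-oxo-3,4-dihydro-2H-chromene-6-carboxylate | COC(=O)c1ccc2c(c1)CC(=O)[C@@](C)(C/C=C/C(C)(C)O)O2
F7 | step 6 | methyl (2R,3S,4S)-3-hydroxy-2-[(2E)-4-hydroxy-4-methylpent-2-en-1-yl]-2-methyl-4-(phenylselanyl)-3,4-dihydro-2H-chromene-6-carboxylate | COC(=O)c1ccc2c(c1)[C@H]([Se]c1ccccc1)[C@@H](O)[C@@](C)(C/C=C/C(C)(C)O)O2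
A1 | alternative 1 | methyl 3-[(2Z)-3,7-dimethylocta-2,6-dien-1-yl]-4-hydroxybenzoate | COC(=O)c1ccc(O)c(C/C=C(/C)CCC=C(C)C)c1
A2 | alternative 1 | methyl 4-hydroxy-3-{[(2R,3S)-3-methyl-3-(4-methylpent-3-en-1-yl)oxiran-2-yl]methyl}benzoate | COC(=O)c1ccc(O)c(C[C@H]2O[C@@]2(C)CCC=C(C)C)c1
A3 | alternative 2 | methyl 3-[(2E)-3,7-dimethylocta-2,6-dien-1-yl]-4-fluorobenzoate | COC(=O)c1ccc(F)c(C/C=C(\C)CCC=C(C)C)c1
A4 | alternative 2 | methyl 3-[(2R,3R)-2,3-dihydroxy-3,7-dimethyloct-6-en-1-yl]-4-fluorobenzoate | COC(=O)c1ccc(F)c(C[C@@H](O)[C@](C)(O)CCC=C(C)C)c1
A5 | alternative 3 | methyl 3,4-didehydrobenzoate | COC(=O)C1=CC#CC=C1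
A6 | alternative 3 | methyl 3-{[(3R)-3,7-dimethylocta-1,6-dien-3-yl]oxy}-4-formylbenzoate | C=C[C@](C)(Oc1cc(C(=O)OC)ccc1C=O)CCC=C(C)C
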